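**Assumption:** the SMILES is read as ent-epicatechin-(4β→8)-epicatechin-4β-ol, i.e. upper unit 2S,3S,4R (2,3-cis-3,4-cis, all-cis) and lower unit 2R,3R,4S (2,3-cis-3,4-trans).

## Retrosynthetic overview

1. Target 18 ⇐ macrocyclic cycloadduct 15 by removing the diester strap, six benzyl ethers and two TBS ethers.
2. 15 ⇐ aldehyde 6 + phloroglucinol ester 12 in one operation (arene hydroxyalkylation → o-quinone methide → intramolecular hetero-Diels–Alder). This forms C4–C4a, C4–C3 and C2–O1, closes the pyran C ring and a 12-membered diolide ring together, and creates all three upper stereocentres.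
3. 6 ⇐ (−)-epicatechin: rings D/E/F and C2/C3 come from the chiral pool, the 4β-OH from DDQ/H2O, the C8 formyl group via the 8-bromide.
4. 12 ⇐ phloroglucinol (ring A) + adipic acid (strap) + aryl alkyne 8 (ring B), joined through a Ru-catalysed Z-selective enol ester formation.
5. Ring order: D/E/F preformed → A and B brought in as arenes → C ring (with the temporary macro-ring) last.

## Route

Step 1
Reactants: 1 (−)-epicatechin
Product: 2 5,7,3',4'-tetra-O-benzyl-(−)-epicatechin
Conditions: BnBr (4.4 equiv), K2CO3, DMF, 0 °C → rt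
Reagents that add atoms: benzyl bromide BrCc1ccccc1
Why: Williamson O-benzylation of the four phenols; the hindered secondary 3-OH is not alkylated by carbonate base and no stereocentre is touched.

Step 2
Reactants: 2 tetra-O-benzyl-epicatechin
Product: 3 5,7,3',4'-tetra-O-benzyl-(−)-epicatechin-4β-ol (2R,3R,4S; 3,4-trans)
Conditions: DDQ (1.5 equiv), CH2Cl2/H2O 20:1, rt
Reagents that add atoms: water O
Why: DDQ benzylic oxidation (hydride abstraction at C4 of the 5,7-dialkoxy ring); water captures the cation anti to the axial 3-OH, which sets C4 as 4β.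

Step 3
Reactants: 3 tetra-O-benzyl-epicatechin-4β-ol
Product: 4 3,4-bis-O-TBS ether of 3
Conditions: TBSOTf (3 equiv), 2,6-lutidine, CH2Cl2, −40 → 0 °C
Reagents that add atoms: tert-butyldimethylsilyl triflate CC(C)(C)[Si](C)(C)OS(=O)(=O)C(F)(F)F
Why: silyl triflate silylation of both hindered trans-diaxial alcohols; the buffered, cold conditions keep the benzylic C4–O bond from ionising, so configuration is retained.

Step 4
Reactants: 4 bis-TBS ether
Product: 5 8-bromo derivative of 4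
Conditions: NBS (1.05 equiv), CH2Cl2, −40 °C
Reagents that add atoms: N-bromosuccinimide BrN1C(=O)CCC1=O
Why: electrophilic aromatic bromination, in which benzylated epicatechins react selectively at C8 with one equivalent of NBS at low temperature.

Step 5
Reactants: 5 aryl bromide
Product: 6 8-formyl derivative of 4 (lower-unit aldehyde)
Conditions: n-BuLi (1.1 equiv), THF, −78 °C; DMF; H2O
Reagents that add atoms: N,N-dimethylformamide CN(C)C=O
Why: bromine–lithium exchange followed by Bouveault formylation; silyl and benzyl ethers tolerate the aryllithium at −78 °C.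

Step 6
Reactants: 7 bis(benzyloxy)benzaldehyde
Product: 8 4-ethynyl-1,2-bis(benzyloxy)benzene
Conditions: dimethyl (1-diazo-2-oxopropyl)phosphonate, K2CO3, MeOH/THF, rt
Reagents that add atoms: Ohira–Bestmann reagent CC(=O)C(=[N+]=[N-])P(=O)(OC)OC
Why: Seyferth–Gilbert/Ohira–Bestmann homologation of an aryl aldehyde to the terminal alkyne.

Step 7
Reactants: 8 aryl alkyne; 9 adipic acid
Product: 10 6-{[(Z)-2-(3,4-bis(benzyloxy)phenyl)ethenyl]oxy}-6-oxohexanoic acid
Conditions: [(p-cymene)RuCl2]2 (2 mol %), P(4-ClC6H4)3, DMAP (cat.), toluene/THF, 60 °C, diacid in fivefold excess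
Reagents that add atoms: none
Why: Ru-catalysed anti-Markovnikov addition of a carboxylic acid to a terminal alkyne (via a Ru-vinylidene) is a pure addition that gives the (Z)-enol ester, and the excess of diacid limits double addition.

Step 8
Reactants: 10 enol ester acid; 11 phloroglucinol
Product: 12 3,5-dihydroxyphenyl (Z)-2-[3,4-bis(benzyloxy)phenyl]ethenyl hexanedioate
Conditions: DCC, DMAP (5 mol %), THF, 0 °C → rt, triol in fivefold excess
Reagents that add atoms: none
Why: Steglich esterification; the large excess of the symmetric triol gives the mono-aryl ester, and the Z-enol ester is untouched at 0 °C.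

Step 9
Reactants: 6 lower-unit aldehyde; 12 phloroglucinol ester
Product: 15 adipoyl-strapped macrocyclic cycloadduct, via benzhydrol adduct 13 (not isolated), via o-quinone methide 14 (not isolated)
Conditions: (R)-TRIP (10 mol %), 4 Å MS, toluene/CH2Cl2, 2 mM, 40 °C, slow addition of the ester (1.2 equiv)
Reagents that add atoms: none
Why: Proposed new method: the chiral phosphoric acid promotes Friedel–Crafts hydroxyalkylation of the phloroglucinol ring by aldehyde 6 (C4–C4a), benzhydrol 13 loses water to the phosphate-bound o-quinone methide 14, and the tethered (Z)-enol ester adds in an inverse-demand intramolecular hetero-Diels–Alder reaction (C3–C4 and C2–O1; pyran ring and 12-membered diolide ring close together), where the electron-rich aryl group directs the regiochemistry as in styrene cycloadditions, the Z-alkene gives 2,3-cis, the endo transition state favoured by the short strap from the peri 5-oxygen on the E-quinone methide gives 3,4-cis, and the chiral phosphate shields one face to give 2S,3S,4R by catalyst control (the catalyst antipode is chosen for this sense); closest known reactions are the Tietze domino Knoevenagel/intramolecular hetero-Diels–Alder reaction and phosphoric-acid-catalysed [4+2] cycloadditions of o-quinone methides with styrenes.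

Step 10
Reactants: 15 macrocyclic cycloadduct
Product: 16 hexa-O-benzyl bis-O-TBS dimer with free upper 3-, 5- and 7-OH
Conditions: K2CO3 (0.3 equiv), MeOH/THF, rt, Ar
Reagents that add atoms: none
Why: base-catalysed transesterification cleaves the aryl and the alkyl ester of the strap; with the B-ring phenols still benzylated, C2 cannot epimerise.

Step 11
Reactants: 16 hexa-O-benzyl dimer
Product: 17 lower-unit 3,4-bis-O-TBS ether of the target
Conditions: H2 (1 atm), Pd(OH)2/C, EtOAc/THF, rt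
Reagents that add atoms: none
Why: hydrogenolysis of six aryl benzyl ethers under neutral aprotic conditions; the bulky silyl ether at C4 of the lower unit blocks benzylic C–O hydrogenolysis, to which a free 4-OH would be prone.

Step 12
Reactants: 17 bis-TBS ether
Product: 18 target, ent-epicatechin-(4β→8)-epicatechin-4β-ol
Conditions: TBAF/AcOH (1:1), THF, 0 °C → rt, Ar; Sephadex LH-20
Reagents that add atoms: none
Why: buffered fluoride desilylation cleaves only Si–O bonds, so the acid- and base-sensitive 4β-OH is released with retention and no stereocentre is touched.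

## Compound list

1 | (−)-epicatechin | Oc1cc(O)c2c(c1)O[C@H](c1ccc(O)c(O)c1)[C@H](O)C2 | starting material
2 | 5,7,3',4'-tetra-O-benzyl-(−)-epicatechin (2R,3R) | O(Cc1ccccc1)c1cc(OCc2ccccc2)c2c(c1)O[C@H](c1ccc(OCc3ccccc3)c(OCc3ccccc3)c1)[C@H](O)C2 | intermediate
3 | 5,7,3',4'-tetra-O-benzyl-epicatechin-4β-ol (2R,3R,4S) | O(Cc1ccccc1)c1cc(OCc2ccccc2)c2c(c1)O[C@H](c1ccc(OCc3ccccc3)c(OCc3ccccc3)c1)[C@H](O)[C@H]2O | intermediate
4 | 3,4-bis-O-TBS ether of 3 (2,3-cis-3,4-trans retained) | O(Cc1ccccc1)c1cc(OCc2ccccc2)c2c(c1)O[C@H](c1ccc(OCc3ccccc3)c(OCc3ccccc3)c1)[C@H](O[Si](C)(C)C(C)(C)C)[C@H]2O[Si](C)(C)C(C)(C)C | intermediate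
5 | 8-bromo derivative of 4 | O(Cc1ccccc1)c1cc(OCc2ccccc2)c2c(c1Br)O[C@H](c1ccc(OCc3ccccc3)c(OCc3ccccc3)c1)[C@H](O[Si](C)(C)C(C)(C)C)[C@H]2O[Si](C)(C)C(C)(C)C | intermediate
6 | 8-formyl derivative of 4 (lower-unit aldehyde) | O(Cc1ccccc1)c1cc(OCc2ccccc2)c2c(c1C=O)O[C@H](c1ccc(OCc3ccccc3)c(OCc3ccccc3)c1)[C@H](O[Si](C)(C)C(C)(C)C)[C@H]2O[Si](C)(C)C(C)(C)C | intermediate
7 | 3,4-bis(benzyloxy)benzaldehyde | O=Cc1ccc(OCc2ccccc2)c(OCc2ccccc2)c1 | starting material
8 | 4-ethynyl-1,2-bis(benzyloxy)benzene | C#Cc1ccc(OCc2ccccc2)c(OCc2ccccc2)c1 | intermediate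
9 | adipic acid | OC(=O)CCCCC(=O)O | starting material
10 | 6-{[(Z)-2-(3,4-bis(benzyloxy)phenyl)ethenyl]oxy}-6-oxohexanoic acid | OC(=O)CCCCC(=O)O/C=C\c1ccc(OCc2ccccc2)c(OCc2ccccc2)c1 | intermediate
11 | phloroglucinol | Oc1cc(O)cc(O)c1 | starting material
12 | 3,5-dihydroxyphenyl (Z)-2-[3,4-bis(benzyloxy)phenyl]ethenyl hexanedioate | Oc1cc(O)cc(OC(=O)CCCCC(=O)O/C=C\c2ccc(OCc3ccccc3)c(OCc3ccccc3)c2)c1 | intermediate
13 | benzhydrol adduct: CHO of 6 converted to CH(OH)–aryl, aryl = 2,4-dihydroxy-6-(acyloxy)phenyl of 12 (carbinol centre unassigned) | O(Cc1ccccc1)c1cc(OCc2ccccc2)c2c(c1C(O)c1c(O)cc(O)cc1OC(=O)CCCCC(=O)O/C=C\c1ccc(OCc3ccccc3)c(OCc3ccccc3)c1)O[C@H](c1ccc(OCc3ccccc3)c(OCc3ccccc3)c1)[C@H](O[Si](C)(C)C(C)(C)C)[C@H]2O[Si](C)(C)C(C)(C)C | intermediate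
14 | o-quinone methide from 13 by loss of water (6-alkylidene-cyclohexa-2,4-dienone) | O(Cc1ccccc1)c1cc(OCc2ccccc2)c2c(c1C=C1C(=O)C=C(O)C=C1OC(=O)CCCCC(=O)O/C=C\c1ccc(OCc3ccccc3)c(OCc3ccccc3)c1)O[C@H](c1ccc(OCc3ccccc3)c(OCc3ccccc3)c1)[C@H](O[Si](C)(C)C(C)(C)C)[C@H]2O[Si](C)(C)C(C)(C)C | intermediate
15 | macrocyclic cycloadduct: upper unit 2S,3S,4R all-cis, 3-O/5-O adipoyl-bridged (12-membered ring), 7-OH free, B-ring di-O-benzyl; 4β→8 to lower unit as in 4 | Oc1cc(OC(=O)CCCCC(=O)O%10)c2c(c1)O[C@@H](c1ccc(OCc3ccccc3)c(OCc3ccccc3)c1)[C@@H]%10[C@H]2c1c(OCc3ccccc3)cc(OCc3ccccc3)c2c1O[C@H](c1ccc(OCc3ccccc3)c(OCc3ccccc3)c1)[C@H](O[Si](C)(C)C(C)(C)C)[C@H]2O[Si](C)(C)C(C)(C)C | intermediate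
16 | hexa-O-benzyl bis-O-TBS dimer, upper 3-, 5-, 7-OH free | Oc1cc(O)c2c(c1)O[C@@H](c1ccc(OCc3ccccc3)c(OCc3ccccc3)c1)[C@@H](O)[C@H]2c1c(OCc3ccccc3)cc(OCc3ccccc3)c2c1O[C@H](c1ccc(OCc3ccccc3)c(OCc3ccccc3)c1)[C@H](O[Si](C)(C)C(C)(C)C)[C@H]2O[Si](C)(C)C(C)(C)C | intermediate
17 | lower-unit 3,4-bis-O-TBS ether of the target | Oc1cc(O)c2c(c1)O[C@@H](c1ccc(O)c(O)c1)[C@@H](O)[C@H]2c1c(O)cc(O)c2c1O[C@H](c1ccc(O)c(O)c1)[C@H](O[Si](C)(C)C(C)(C)C)[C@H]2O[Si](C)(C)C(C)(C)C | intermediate
18 | ent-epicatechin-(4β→8)-epicatechin-4β-ol (CNP0114173.1) | Oc1cc(O)c2c(c1)O[C@@H](c1ccc(O)c(O)c1)[C@@H](O)[C@H]2c1c(O)cc(O)c2c1O[C@H](c1ccc(O)c(O)c1)[C@H](O)[C@H]2O | target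

## Step count and risks

Total steps: 12. Longest linear sequence: 9 (steps 1–5, then 9–12).

The three steps most likely to fail are 9, 3 and 5.

Step 9 is the main risk. The hindered, electron-rich aldehyde may condense slowly, the macrocyclic cycloaddition may lose to oligomerisation, and neither the endo/facial selectivity nor the E-geometry of the quinone methide next to the peri acyloxy group is proven. If phloroglucinol ester 12 reacts at the carbon between its two free OH groups instead, the 7-O-strapped regioisomer results and converges at 16. The fallback sets out from bromide 5 and comes back at 17. 2,4,6-Trihydroxybenzaldehyde is dibenzylated (BnBr, K2CO3) to 2-hydroxy-4,6-bis(benzyloxy)benzaldehyde F1. Bromine–lithium exchange on 5 and addition to the lithium phenoxide of F1 (LiHMDS) gives the isolable o-hydroxybenzhydrol F2. F2 and the untethered (Z)-enol acetate F3 (from alkyne 8 and acetic acid under the step-7 Ru conditions) undergo the phosphoric-acid-catalysed intermolecular o-quinone methide [4+2] cycloaddition to the 3-O-acetyl octa-O-benzyl dimer F4. Methanolysis gives the 3-ol F5, and hydrogenolysis of its eight benzyl ethers gives 17.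

Step 3 is the second risk. The benzylic 4-OH may ionise under the silyl triflate, or the second silylation of the trans-diaxial diol may stall. The fallback sets out from 2 and comes back at 4. The 3-OH is silylated first (TBSCl, imidazole) to the 3-O-TBS ether F6. DDQ oxidation of F6 in the presence of tert-butyldimethylsilanol then traps the C4 cation directly as the 4β-silyl ether, trans to the 3-OTBS group, giving 4 without O-silylation of a benzylic alcohol.

Step 5 is the third risk. Halogen–metal exchange on a hexasubstituted arene flanked by benzyl ethers may give protonation or ether cleavage. The fallback sets out from 5 and comes back at 6. Stille coupling with tributyl(vinyl)stannane (Pd/P(t-Bu)3, CsF) gives the 8-vinyl compound F7, and Lemieux–Johnson cleavage (cat. OsO4, NaIO4, 2,6-lutidine, dioxane/H2O) gives aldehyde 6.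

## Further compounds

F1 | step 9 | 2-hydroxy-4,6-bis(benzyloxy)benzaldehyde | O=Cc1c(O)cc(OCc2ccccc2)cc1OCc2ccccc2
F2 | step 9 | o-hydroxybenzhydrol from 5 and F1 (carbinol centre unassigned) | O(Cc1ccccc1)c1cc(OCc2ccccc2)c2c(c1C(O)c1c(O)cc(OCc3ccccc3)cc1OCc3ccccc3)O[C@H](c1ccc(OCc3ccccc3)c(OCc3ccccc3)c1)[C@H](O[Si](C)(C)C(C)(C)C)[C@H]2O[Si](C)(C)C(C)(C)C
F3 | step 9 | (Z)-2-[3,4-bis(benzyloxy)phenyl]ethenyl acetate | CC(=O)O/C=C\c1ccc(OCc2ccccc2)c(OCc2ccccc2)c1
F4 | step 9 | 3-O-acetyl octa-O-benzyl bis-O-TBS dimer (upper 2S,3S,4R) | O(Cc1ccccc1)c1cc(OCc2ccccc2)c2c(c1)O[C@@H](c1ccc(OCc3ccccc3)c(OCc3ccccc3)c1)[C@@H](OC(C)=O)[C@H]2c1c(OCc3ccccc3)cc(OCc3ccccc3)c2c1O[C@H](c1ccc(OCc3ccccc3)c(OCc3ccccc3)c1)[C@H](O[Si](C)(C)C(C)(C)C)[C@H]2O[Si](C)(C)C(C)(C)C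
F5 | step 9 | octa-O-benzyl bis-O-TBS dimer 3-ol | O(Cc1ccccc1)c1cc(OCc2ccccc2)c2c(c1)O[C@@H](c1ccc(OCc3ccccc3)c(OCc3ccccc3)c1)[C@@H](O)[C@H]2c1c(OCc3ccccc3)cc(OCc3ccccc3)c2c1O[C@H](c1ccc(OCc3ccccc3)c(OCc3ccccc3)c1)[C@H](O[Si](C)(C)C(C)(C)C)[C@H]2O[Si](C)(C)C(C)(C)C
F6 | step 3 | 3-O-TBS-5,7,3',4'-tetra-O-benzyl-(−)-epicatechin | O(Cc1ccccc1)c1cc(OCc2ccccc2)c2c(c1)O[C@H](c1ccc(OCc3ccccc3)c(OCc3ccccc3)c1)[C@H](O[Si](C)(C)C(C)(C)C)C2
F7 | step 5 | 8-vinyl derivative of 4 | O(Cc1ccccc1)c1cc(OCc2ccccc2)c2c(c1C=C)O[C@H](c1ccc(OCc3ccccc3)c(OCc3ccccc3)c1)[C@H](O[Si](C)(C)C(C)(C)C)[C@H]2O[Si](C)(C)C(C)(C)C
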